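**Plan**
- Retrosynthetic cuts, in order: the C4–C4a bond of the flavan (made as a 2H-chromene from an aryl propargyl ether, C3=C4 then saturated); the O1–C2 ether bond (Mitsunobu); the chromenone C3–aryl bond (Suzuki–Miyaura).
- Forward: apigenin → tribenzyl ether → 3-iodide; 3,5-bis(benzyloxy)phenol → silyl ether → boronate; biaryl coupling and desilylation; etherification with an (R)-1-arylpropynol; gold-catalysed closure of the pyran ring; one hydrogenation that saturates C3=C4 and removes all six benzyl-type groups.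
- Enabling feature: in the cyclization substrate the ether oxygen (future O1) is para to the chromenon-3-yl carbon (future C6) on a ring whose two other oxygens carry identical benzyl groups. The two CH carbons ortho to that oxygen are therefore constitutionally equivalent, each ortho or para to three oxygens, and closure at either gives only the 6-linked flavan.
- Stereochemistry: C2 is set as the (R)-carbinol by Midland reduction of an aryl ethynyl ketone, inverted to (S) in the Mitsunobu step, and is a spectator in ring closure and hydrogenation.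

Key step: step 12

Remark on the chemistry: the target carries no descriptor for the aryl–aryl axis between chromenone C3 and flavan C6, so the axis is treated as stereochemically undefined and rotamers about it count as one compound.

**Step 1**
Reactants: 1 apigenin [5,7-dihydroxy-2-(4-hydroxyphenyl)-4H-chromen-4-one]
Product: 2 5,7-bis(benzyloxy)-2-[4-(benzyloxy)phenyl]-4H-chromen-4-one
Conditions: BnBr (excess), K2CO3, Bu4NI (cat.), DMF, 80 °C
Reagents that add atoms: benzyl bromide, BrCc1ccccc1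
Why: Williamson etherification of all three phenoxides, in which the hydrogen-bonded 5-OH reacts last and is driven by excess bromide and heat.

**Step 2**
Reactants: 2 5,7-bis(benzyloxy)-2-[4-(benzyloxy)phenyl]-4H-chromen-4-one
Product: 4 5,7-bis(benzyloxy)-2-[4-(benzyloxy)phenyl]-3-iodo-4H-chromen-4-one, via 3-lithiochromenone 3 (not isolated)
Conditions: LiN(iPr)2, THF, −78 °C; then I2, −78 °C → rt
Reagents that add atoms: lithium diisopropylamide, [Li+].CC(C)[N-]C(C)C (lithium of 3); iodine, II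
Why: lithiation–iodination of a flavone, in which the amide base removes the only vinylic proton (C3–H, next to the carbonyl) and the vinyllithium is trapped by iodine.

**Step 3**
Reactants: 5 3,5-bis(benzyloxy)phenol
Product: 6 [3,5-bis(benzyloxy)phenoxy]tri(propan-2-yl)silane
Conditions: iPr3SiCl, imidazole, DMF, rt
Reagents that add atoms: chlorotri(propan-2-yl)silane, CC(C)[Si](Cl)(C(C)C)C(C)C
Why: standard silylation of a phenol, which marks the oxygen that becomes O1 with a bulky group that neither directs nor allows metalation next to it.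

**Step 4**
Reactants: 6 [3,5-bis(benzyloxy)phenoxy]tri(propan-2-yl)silane
Product: 8 2-[2,6-bis(benzyloxy)-4-{[tri(propan-2-yl)silyl]oxy}phenyl]-4,4,5,5-tetramethyl-1,3,2-dioxaborolane, via aryllithium 7 (not isolated)
Conditions: n-BuLi, THF, −20 → 0 °C; then iPrOBpin, −78 °C → rt; NH4Cl (aq)
Reagents that add atoms: n-butyllithium, [Li]CCCC (lithium of 7); 2-isopropoxy-4,4,5,5-tetramethyl-1,3,2-dioxaborolane, CC(C)OB1OC(C)(C)C(C)(C)O1
Why: directed ortho-metalation at the one carbon flanked by both benzyloxy groups (cooperative 1,3-direction, the silyloxy side being shielded), followed by borylation of the aryllithium.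

**Step 5**
Reactants: 4 5,7-bis(benzyloxy)-2-[4-(benzyloxy)phenyl]-3-iodo-4H-chromen-4-one; 8 2-[2,6-bis(benzyloxy)-4-{[tri(propan-2-yl)silyl]oxy}phenyl]-4,4,5,5-tetramethyl-1,3,2-dioxaborolane
Product: 9 5,7-bis(benzyloxy)-2-[4-(benzyloxy)phenyl]-3-[2,6-bis(benzyloxy)-4-{[tri(propan-2-yl)silyl]oxy}phenyl]-4H-chromen-4-one
Conditions: Pd(OAc)2 (cat.), SPhos, K3PO4, toluene/H2O, 90 °C
Reagents that add atoms: none
Why: Suzuki–Miyaura coupling of a 3-iodochromenone, with a bulky electron-rich biarylphosphine chosen to carry oxidative addition and transmetalation at two ortho-disubstituted partners.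

**Step 6**
Reactants: 9 5,7-bis(benzyloxy)-2-[4-(benzyloxy)phenyl]-3-[2,6-bis(benzyloxy)-4-{[tri(propan-2-yl)silyl]oxy}phenyl]-4H-chromen-4-one
Product: 10 5,7-bis(benzyloxy)-2-[4-(benzyloxy)phenyl]-3-[2,6-bis(benzyloxy)-4-hydroxyphenyl]-4H-chromen-4-one
Conditions: Bu4NF, THF, 0 °C; NH4Cl (aq)
Reagents that add atoms: none
Why: fluoride cleavage of the aryl silyl ether should free only the phenol para to the chromenonyl group, the benzyl ethers being inert.

**Step 7**
Reactants: 11 4-hydroxybenzaldehyde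
Product: 12 benzyl 4-formylphenyl carbonate
Conditions: CbzCl, Et3N, CH2Cl2, 0 °C
Reagents that add atoms: benzyl chloroformate, O=C(Cl)OCc1ccccc1
Why: O-acylation of the phenol gives a carbonate that is removable by hydrogenolysis and turns the oxygen into a poor donor toward the future benzylic carbon.

**Step 8**
Reactants: 12 benzyl 4-formylphenyl carbonate
Product: 13 rac-benzyl 4-(1-hydroxyprop-2-yn-1-yl)phenyl carbonate
Conditions: HC≡CMgBr, THF, −78 → −40 °C; NH4Cl (aq), cold
Reagents that add atoms: ethynylmagnesium bromide, C#C[Mg]Br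
Why: Grignard 1,2-addition to the aldehyde, which at low temperature is far faster than attack at the aryl carbonate.

**Step 9**
Reactants: 13 rac-benzyl 4-(1-hydroxyprop-2-yn-1-yl)phenyl carbonate
Product: 14 benzyl 4-(prop-2-ynoyl)phenyl carbonate
Conditions: MnO2 (activated, excess), CH2Cl2, rt
Reagents that add atoms: none
Why: MnO2 oxidation of a benzylic–propargylic alcohol to the aryl ethynyl ketone under neutral conditions that spare the carbonate.

**Step 10**
Reactants: 14 benzyl 4-(prop-2-ynoyl)phenyl carbonate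
Product: 15 benzyl 4-[(1R)-1-hydroxyprop-2-yn-1-yl]phenyl carbonate
Conditions: (S)-Alpine-Borane [B-isopinocampheyl-9-borabicyclo[3.3.1]nonane from (−)-α-pinene], THF (concentrated), rt; MeCHO; then HOCH2CH2NH2, Et2O, 0 °C
Reagents that add atoms: none
Why: Midland reduction, in which the β-hydride of the isopinocampheyl group is delivered through a boat-like six-membered transition state with the slim ethynyl group next to the pinane methyl, so the reagent from (−)-α-pinene should give the (R)-carbinol (aryl outranks ethynyl).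

**Step 11**
Reactants: 10 5,7-bis(benzyloxy)-2-[4-(benzyloxy)phenyl]-3-[2,6-bis(benzyloxy)-4-hydroxyphenyl]-4H-chromen-4-one; 15 benzyl 4-[(1R)-1-hydroxyprop-2-yn-1-yl]phenyl carbonate
Product: 16 benzyl 4-[(1S)-1-{3,5-bis(benzyloxy)-4-[5,7-bis(benzyloxy)-2-(4-(benzyloxy)phenyl)-4-oxo-4H-chromen-3-yl]phenoxy}prop-2-yn-1-yl]phenyl carbonate
Conditions: PPh3, DIAD, toluene, 0 °C → rt
Reagents that add atoms: none
Why: Mitsunobu etherification of the unhindered phenol, in which SN2 displacement of the alkoxyphosphonium group inverts the carbinol carbon from (R) to (S) and the carbonate-deactivated aryl group disfavours ionization.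

**Step 12**
Reactants: 16 benzyl 4-[(1S)-1-{3,5-bis(benzyloxy)-4-[5,7-bis(benzyloxy)-2-(4-(benzyloxy)phenyl)-4-oxo-4H-chromen-3-yl]phenoxy}prop-2-yn-1-yl]phenyl carbonate
Product: 17 benzyl 4-[(2S)-5,7-bis(benzyloxy)-6-{5,7-bis(benzyloxy)-2-[4-(benzyloxy)phenyl]-4-oxo-4H-chromen-3-yl}-2H-chromen-2-yl]phenyl carbonate
Conditions: Ph3PAuNTf2 (cat.), CH2Cl2, rt, exclusion of light
Reagents that add atoms: none
Why: The cationic phosphine–gold centre binds the terminal alkyne, and the ring carbon ortho to the ether oxygen, which is ortho or para to three oxygen substituents, attacks the terminal alkyne carbon anti to gold; the arenium ion then loses a proton and protodeauration of the vinyl–gold bond releases the catalyst. The closest known reaction type is the gold- or platinum-catalysed intramolecular hydroarylation of aryl propargyl ethers to 2H-chromenes. The single new ring, the pyran ring of the flavan unit, closes in the 6-endo-dig mode. No new stereocenter is formed: C2 is the former propargylic carbon, no bond to it is made or broken, so the (S) configuration from step 11 is carried through. The step needs site selectivity, endo over exo selectivity and an intact C2–O bond: the two ortho carbons are exchanged by rotation about the aryl–chromenone bond so both give the 6-linked product, the terminal alkyne on an aryl–O tether favours the endo mode, and the carbonate on the para oxygen of the 2-aryl group withholds the donor that would stabilise a benzylic–propargylic cation.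

**Step 13**
Reactants: 17 benzyl 4-[(2S)-5,7-bis(benzyloxy)-6-{5,7-bis(benzyloxy)-2-[4-(benzyloxy)phenyl]-4-oxo-4H-chromen-3-yl}-2H-chromen-2-yl]phenyl carbonate
Product: 18 3-[(2S)-5,7-dihydroxy-2-(4-hydroxyphenyl)-3,4-dihydro-2H-chromen-6-yl]-5,7-dihydroxy-2-(4-hydroxyphenyl)-4H-chromen-4-one
Conditions: H2 (1 atm), 10% Pd/C, THF/MeOH, rt, exclusion of light
Reagents that add atoms: none
Why: heterogeneous hydrogenation should saturate the cis-disubstituted styrenic C3=C4 bond and cleave the five benzyl ethers and the benzyl carbonate (which then loses CO2) in one operation, while the tetrasubstituted chromenone double bond and the C2 stereocenter are left alone under neutral, low-pressure conditions.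

**Compound list**
1 | apigenin, 5,7-dihydroxy-2-(4-hydroxyphenyl)-4H-chromen-4-one | O=c1cc(-c2ccc(O)cc2)oc2cc(O)cc(O)c12 | starting material
2 | 5,7-bis(benzyloxy)-2-[4-(benzyloxy)phenyl]-4H-chromen-4-one | O=c1cc(-c2ccc(OCc3ccccc3)cc2)oc2cc(OCc3ccccc3)cc(OCc3ccccc3)c12 | intermediate
3 | 5,7-bis(benzyloxy)-2-[4-(benzyloxy)phenyl]-3-lithio-4H-chromen-4-one | O=c1c([Li])c(-c2ccc(OCc3ccccc3)cc2)oc2cc(OCc3ccccc3)cc(OCc3ccccc3)c12 | intermediate
4 | 5,7-bis(benzyloxy)-2-[4-(benzyloxy)phenyl]-3-iodo-4H-chromen-4-one | O=c1c(I)c(-c2ccc(OCc3ccccc3)cc2)oc2cc(OCc3ccccc3)cc(OCc3ccccc3)c12 | intermediate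
5 | 3,5-bis(benzyloxy)phenol | Oc1cc(OCc2ccccc2)cc(OCc2ccccc2)c1 | starting material
6 | [3,5-bis(benzyloxy)phenoxy]tri(propan-2-yl)silane | CC(C)[Si](Oc1cc(OCc2ccccc2)cc(OCc2ccccc2)c1)(C(C)C)C(C)C | intermediate
7 | [2,6-bis(benzyloxy)-4-{[tri(propan-2-yl)silyl]oxy}phenyl]lithium | [Li]c1c(OCc2ccccc2)cc(O[Si](C(C)C)(C(C)C)C(C)C)cc1OCc1ccccc1 | intermediate
8 | 2-[2,6-bis(benzyloxy)-4-{[tri(propan-2-yl)silyl]oxy}phenyl]-4,4,5,5-tetramethyl-1,3,2-dioxaborolane | CC1(C)OB(OC1(C)C)c1c(OCc2ccccc2)cc(O[Si](C(C)C)(C(C)C)C(C)C)cc1OCc1ccccc1 | intermediate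
9 | 5,7-bis(benzyloxy)-2-[4-(benzyloxy)phenyl]-3-[2,6-bis(benzyloxy)-4-{[tri(propan-2-yl)silyl]oxy}phenyl]-4H-chromen-4-one | O=c1c(-c2c(OCc3ccccc3)cc(O[Si](C(C)C)(C(C)C)C(C)C)cc2OCc2ccccc2)c(-c2ccc(OCc3ccccc3)cc2)oc2cc(OCc3ccccc3)cc(OCc3ccccc3)c12 | intermediate
10 | 5,7-bis(benzyloxy)-2-[4-(benzyloxy)phenyl]-3-[2,6-bis(benzyloxy)-4-hydroxyphenyl]-4H-chromen-4-one | O=c1c(-c2c(OCc3ccccc3)cc(O)cc2OCc2ccccc2)c(-c2ccc(OCc3ccccc3)cc2)oc2cc(OCc3ccccc3)cc(OCc3ccccc3)c12 | intermediate
11 | 4-hydroxybenzaldehyde | O=Cc1ccc(O)cc1 | starting material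
12 | benzyl 4-formylphenyl carbonate | O=Cc1ccc(OC(=O)OCc2ccccc2)cc1 | intermediate
13 | rac-benzyl 4-(1-hydroxyprop-2-yn-1-yl)phenyl carbonate | C#CC(O)c1ccc(OC(=O)OCc2ccccc2)cc1 | intermediate
14 | benzyl 4-(prop-2-ynoyl)phenyl carbonate | C#CC(=O)c1ccc(OC(=O)OCc2ccccc2)cc1 | intermediate
15 | benzyl 4-[(1R)-1-hydroxyprop-2-yn-1-yl]phenyl carbonate | C#C[C@@H](O)c1ccc(OC(=O)OCc2ccccc2)cc1 | intermediate
16 | benzyl 4-[(1S)-1-{3,5-bis(benzyloxy)-4-[5,7-bis(benzyloxy)-2-(4-(benzyloxy)phenyl)-4-oxo-4H-chromen-3-yl]phenoxy}prop-2-yn-1-yl]phenyl carbonate | C#C[C@H](Oc1cc(OCc2ccccc2)c(-c2c(-c3ccc(OCc4ccccc4)cc3)oc3cc(OCc4ccccc4)cc(OCc4ccccc4)c3c2=O)c(OCc2ccccc2)c1)c1ccc(OC(=O)OCc2ccccc2)cc1 | intermediate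
17 | benzyl 4-[(2S)-5,7-bis(benzyloxy)-6-{5,7-bis(benzyloxy)-2-[4-(benzyloxy)phenyl]-4-oxo-4H-chromen-3-yl}-2H-chromen-2-yl]phenyl carbonate | O=c1c(-c2c(OCc3ccccc3)cc3c(c2OCc2ccccc2)C=C[C@@H](c2ccc(OC(=O)OCc4ccccc4)cc2)O3)c(-c2ccc(OCc3ccccc3)cc2)oc2cc(OCc3ccccc3)cc(OCc3ccccc3)c12 | intermediate
18 | 3-[(2S)-5,7-dihydroxy-2-(4-hydroxyphenyl)-3,4-dihydro-2H-chromen-6-yl]-5,7-dihydroxy-2-(4-hydroxyphenyl)-4H-chromen-4-one | O=c1c(-c2c(O)cc3c(c2O)CC[C@@H](c2ccc(O)cc2)O3)c(-c2ccc(O)cc2)oc2cc(O)cc(O)c12 | target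

**Step count**
Total: 13 steps. Longest linear sequence: 7 steps (for example 11 → 12 → 13 → 14 → 15 → 16 → 17 → 18; the branches from 1 and from 5 are equally long).

**Steps most likely to fail**

Step 12. The gold-activated substrate may ionize at the benzylic–propargylic C–O bond (loss of configuration, or migration of the aryl group from oxygen to carbon), or it may close in the 5-exo mode. The fallback closes the pyran ring at O1–C2 instead; it sets out from 10 and returns at 18. Ortho-formylation of 10 (MgCl2, Et3N, paraformaldehyde, MeCN, reflux) should give the salicylaldehyde 3-[2,6-bis(benzyloxy)-3-formyl-4-hydroxyphenyl]-5,7-bis(benzyloxy)-2-[4-(benzyloxy)phenyl]-4H-chromen-4-one F1. Claisen–Schmidt condensation with 1-[4-(benzyloxy)phenyl]ethan-1-one (KOH, EtOH/THF) would give the (E)-enone F2. Hydrogenation of only the enone double bond (H2, RhCl(PPh3)3) would give the saturated aryl ketone F3. Corey–Bakshi–Shibata reduction with the (S)-methyl oxazaborolidine and BH3·SMe2 should deliver the (R)-carbinol F4, the aryl group acting as the large substituent. Intramolecular Mitsunobu etherification (PPh3, DIAD, toluene, 0 °C) would then close the ring with inversion to the (2S)-flavan hexabenzyl ether F5. Hydrogenolysis (H2, Pd/C) of F5 gives 18.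

Step 5. Protodeboronation of the electron-rich, di-ortho-alkoxy boronate may outrun a slow transmetalation at the congested C3 position. The fallback forms the same carbon–carbon bond at the unhindered sp3 stage and builds the chromenone afterwards; it sets out from 6 and returns at 9. Metalation of 6 as in step 4 (through 7) and quenching with I2 should give the aryl iodide [3,5-bis(benzyloxy)-4-iodophenoxy]tri(propan-2-yl)silane F6. Palladium-catalysed ketone α-arylation of 1-[2,4,6-tris(benzyloxy)phenyl]ethan-1-one with F6 (Pd(OAc)2, XPhos, NaOtBu, toluene, 80 °C) would give the deoxybenzoin 1-[2,4,6-tris(benzyloxy)phenyl]-2-[2,6-bis(benzyloxy)-4-{[tri(propan-2-yl)silyl]oxy}phenyl]ethan-1-one F7. Chelation-controlled removal of one benzyl group ortho to the carbonyl (MgBr2·OEt2, toluene/Et2O, heat) would give the 2-hydroxy deoxybenzoin F8. Aroylation with 4-(benzyloxy)benzoyl chloride, acyl transfer and cyclodehydration (K2CO3, acetone, reflux; Baker–Venkataraman type) then closes the chromenone ring to 9.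

Step 13. The allylic and benzylic C2–O bond may undergo hydrogenolysis before the C3=C4 bond is saturated, or the chromenone may be over-reduced. The fallback separates the two tasks and avoids the metal surface; it sets out from 17 and returns at 18. Diimide reduction (2-nitrobenzenesulfonyl hydrazide, Et3N, CH2Cl2, rt) should saturate only the disubstituted C3=C4 bond and give the protected flavan benzyl 4-[(2S)-5,7-bis(benzyloxy)-6-{5,7-bis(benzyloxy)-2-[4-(benzyloxy)phenyl]-4-oxo-4H-chromen-3-yl}-3,4-dihydro-2H-chromen-2-yl]phenyl carbonate F9. Lewis-acid debenzylation (BCl3, pentamethylbenzene, CH2Cl2, −78 °C) would remove the five benzyl ethers and the benzyl carbonate to give 18.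

**Further compounds**
F1 | step 12 | 3-[2,6-bis(benzyloxy)-3-formyl-4-hydroxyphenyl]-5,7-bis(benzyloxy)-2-[4-(benzyloxy)phenyl]-4H-chromen-4-one | O=Cc1c(O)cc(OCc2ccccc2)c(-c2c(-c3ccc(OCc4ccccc4)cc3)oc3cc(OCc4ccccc4)cc(OCc4ccccc4)c3c2=O)c1OCc1ccccc1
F2 | step 12 | (E)-3-{2,4-bis(benzyloxy)-3-[5,7-bis(benzyloxy)-2-(4-(benzyloxy)phenyl)-4-oxo-4H-chromen-3-yl]-6-hydroxyphenyl}-1-[4-(benzyloxy)phenyl]prop-2-en-1-one | O=C(/C=C/c1c(O)cc(OCc2ccccc2)c(-c2c(-c3ccc(OCc4ccccc4)cc3)oc3cc(OCc4ccccc4)cc(OCc4ccccc4)c3c2=O)c1OCc1ccccc1)c1ccc(OCc2ccccc2)cc1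
F3 | step 12 | 3-{2,4-bis(benzyloxy)-3-[5,7-bis(benzyloxy)-2-(4-(benzyloxy)phenyl)-4-oxo-4H-chromen-3-yl]-6-hydroxyphenyl}-1-[4-(benzyloxy)phenyl]propan-1-one | O=C(CCc1c(O)cc(OCc2ccccc2)c(-c2c(-c3ccc(OCc4ccccc4)cc3)oc3cc(OCc4ccccc4)cc(OCc4ccccc4)c3c2=O)c1OCc1ccccc1)c1ccc(OCc2ccccc2)cc1
F4 | step 12 | 5,7-bis(benzyloxy)-2-[4-(benzyloxy)phenyl]-3-{2,6-bis(benzyloxy)-3-[(3R)-3-(4-(benzyloxy)phenyl)-3-hydroxypropyl]-4-hydroxyphenyl}-4H-chromen-4-one | O[C@H](CCc1c(O)cc(OCc2ccccc2)c(-c2c(-c3ccc(OCc4ccccc4)cc3)oc3cc(OCc4ccccc4)cc(OCc4ccccc4)c3c2=O)c1OCc1ccccc1)c1ccc(OCc2ccccc2)cc1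
F5 | step 12 | 5,7-bis(benzyloxy)-2-[4-(benzyloxy)phenyl]-3-{(2S)-5,7-bis(benzyloxy)-2-[4-(benzyloxy)phenyl]-3,4-dihydro-2H-chromen-6-yl}-4H-chromen-4-one | O=c1c(-c2c(OCc3ccccc3)cc3c(c2OCc2ccccc2)CC[C@@H](c2ccc(OCc4ccccc4)cc2)O3)c(-c2ccc(OCc3ccccc3)cc2)oc2cc(OCc3ccccc3)cc(OCc3ccccc3)c12
F6 | step 5 | [3,5-bis(benzyloxy)-4-iodophenoxy]tri(propan-2-yl)silane | CC(C)[Si](Oc1cc(OCc2ccccc2)c(I)c(OCc2ccccc2)c1)(C(C)C)C(C)C
F7 | step 5 | 1-[2,4,6-tris(benzyloxy)phenyl]-2-[2,6-bis(benzyloxy)-4-{[tri(propan-2-yl)silyl]oxy}phenyl]ethan-1-one | O=C(Cc1c(OCc2ccccc2)cc(O[Si](C(C)C)(C(C)C)C(C)C)cc1OCc1ccccc1)c1c(OCc2ccccc2)cc(OCc2ccccc2)cc1OCc1ccccc1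
F8 | step 5 | 1-[2,4-bis(benzyloxy)-6-hydroxyphenyl]-2-[2,6-bis(benzyloxy)-4-{[tri(propan-2-yl)silyl]oxy}phenyl]ethan-1-one | O=C(Cc1c(OCc2ccccc2)cc(O[Si](C(C)C)(C(C)C)C(C)C)cc1OCc1ccccc1)c1c(O)cc(OCc2ccccc2)cc1OCc1ccccc1
F9 | step 13 | benzyl 4-[(2S)-5,7-bis(benzyloxy)-6-{5,7-bis(benzyloxy)-2-[4-(benzyloxy)phenyl]-4-oxo-4H-chromen-3-yl}-3,4-dihydro-2H-chromen-2-yl]phenyl carbonate | O=c1c(-c2c(OCc3ccccc3)cc3c(c2OCc2ccccc2)CC[C@@H](c2ccc(OC(=O)OCc4ccccc4)cc2)O3)c(-c2ccc(OCc3ccccc3)cc2)oc2cc(OCc3ccccc3)cc(OCc3ccccc3)c12
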